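The rate constants are made up; no experiment stands behind them.

3 questions stand on this flask and its changes.

- the first product and crystals together standing at 40 min, as a percentage of the substrate charged
- the change that raises the amount of first product and crystals together at 40 min, in percent of the substrate charged most ("none" if none brings more than 2 percentage points) (south-west / west / south / none)
- amount of first product and crystals together at 40 min, in percent of the substrate charged, after south

- south-west: doubling the amount of coupling partner, all else as stated
- west: doubling the solubility in step 1, all else as stated
- south: doubling the dissolution coefficient of step 1, all else as stated

substrate 1.1 M; coupling partner 2.00 equiv; time 40 min

    crystals ⇌ first product, rate k1*(cs1 - [first product]) while solid is left; crystals form when [first product] > cs1 (cs1 = 14 mM, k1 = 1.3 min⁻¹)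
    substrate + coupling partner → first product (k2 = 0.16 M⁻¹ min⁻¹)
    coupling partner + first product → bis adduct (k3 = 0.38 M⁻¹ min⁻¹)

- amounts and yields of first product count crystals too
- given per volume of solution although it is solid: crystals
- run time (flask): 40 min

Which concentration sets the order of the over-reaction? Dissolved [first product], together with [coupling partner]. Crystals do not stand in that step.

Does dissolved [first product] sit at its solubility? Not while the charge is fresh, by my reckoning. At the charged [coupling partner] of 2.20 M, its pseudo-first-order loss to bis adduct runs at 0.836 min⁻¹. Its exit to crystals runs at 1.3 min⁻¹. Balancing the making against both exits puts [first product] near 0.190 M, far above the solubility of 14 mM.

What do you carry from that? The capture share: the exit to bis adduct over the sum of both exits, 39.1% at the charge. It is the part of new first product caught before it crystallises, while [first product] stands far above its solubility.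

Isn't that a figure for the charged [coupling partner]? Yes. The share shrinks as [coupling partner] falls, so I give no yield by hand.

And the changes? South lowers the share at the charge to 24.3%. South-west raises it to 56.3%. West leaves it at 39.1%, since the solubility does not stand in it. My pick is south.

The forecast gives 58%, south and 65%: "Faster crystal exchange (south) pulls the early supersaturation down".

The simulation gives 58.5%, south as the best change, and 66.5% after it, a gain of 8 percentage points. West moves the flask by −11 points, south-west by −37 points. By 4.00 min this flask has turned 32.8% of the substrate used into bis adduct, against a share of 39.1% at the charge. The neighbour flask with 1.20 equiv of coupling partner, all else as here, has a share of 27.8% at its charge. By 40.0 min that neighbour has turned 22.1% of the substrate used into bis adduct, and it ends with first product and crystals together at 69.2%.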